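Everything rests on cutting the C6–C7 bond of the ten-membered ring together with the C19–O7 lactone bond. The key step exploits C7, which is at once the allylic carbinol carbon beside the C5=C6 alkene, the neighbour of the tertiary carbinol C8 and the carrier of the lactone oxygen: a Nozaki–Hiyama–Kishi addition of the Z-alkenyl iodide at C6 to the C7 aldehyde closes the ten-membered ring, sets C7 and arms the C7 alkoxide to close the γ-lactone on the C19 methyl ester. The precursor is a fully substituted ring A cyclohexene bearing the C2–C6 iodoalkene arm on C1 and the C7 aldehyde/C19 ester arm (C8, C9, C17 set) on C10.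

Key step: step 23

Remark: briarane numbering is used for all intermediates; 3,5-dibromo-2H-pyran-2-one, 5-hydroxyfuran-2(5H)-one and (+)-menthol are taken to be purchasable, and the C8 hydroxyl is carried as a triethylsilyl (TES) ether.

Step 1
Reactants: 1 5-hydroxyfuran-2(5H)-one
Product: 2 (5S)-5-[(1S,2R,5S)-menthyloxy]furan-2(5H)-one
Conditions: (+)-menthol, camphorsulfonic acid (cat.), PhMe, reflux (water separator); crystallisation from petroleum ether, mother liquor re-equilibrated with acid
Reagents that add atoms: (1S,2R,5S)-(+)-menthol, O[C@H]1C[C@@H](C)CC[C@@H]1C(C)C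
Why: Acid-catalysed acetal exchange at the hemiacylal carbon should give both C5 epimers, and crystallisation of the 5S epimer with re-equilibration of the rest (crystallisation-induced diastereomer transformation) sets the single stereocentre of the dienophile under control of the menthyl auxiliary.

Step 2
Reactants: 3 3,5-dibromo-2H-pyran-2-one
Product: 4 5-bromo-3-methyl-2H-pyran-2-one
Conditions: SnMe4, Pd(PPh3)4 (cat.), PhMe, 100 °C (sealed tube)
Reagents that add atoms: tetramethylstannane, C[Sn](C)(C)C
Why: Stille cross-coupling, in which zerovalent palladium should insert selectively into the more electron-poor C3–Br bond next to the lactone carbonyl, so that the methyl group (the later C15) enters at C3 and the C5 bromide stays as an activating group that is removed later.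

Step 3
Reactants: 4 5-bromo-3-methyl-2H-pyran-2-one; 2 (5S)-5-[(1S,2R,5S)-menthyloxy]furan-2(5H)-one
Product: 5 endo/anti cycloadduct (ring A with C13 bromide; bridged C2(=O)–O12 lactone; cis-fused menthyloxy γ-lactone across C10–C11)
Conditions: CH2Cl2, 12 kbar, 30 °C
Reagents that add atoms: none
Why: Diels–Alder reaction of a 2-pyrone with an electron-poor alkene, run under pressure below the temperature of CO2 loss: the more nucleophilic C6 terminus of the pyrone should bond to the β-carbon and the methyl-bearing C3 to the α-carbon of the butenolide, the butenolide carbonyl lies endo (so C9 and C20 end up anti to the new lactone bridge) and the diene adds anti to the menthyloxy group, which sets C1, C10, C11 and C12 together in the absolute sense of the target.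

Step 4
Reactants: 5 endo/anti cycloadduct
Product: 6 bridged lactone with C9 carboxylic acid on C10 and C20 as a 1,3-dithiolan-2-yl group on C11 (C13 bromide kept)
Conditions: HSCH2CH2SH, BF3·OEt2, CH2Cl2, 0 °C → rt
Reagents that add atoms: ethane-1,2-dithiol, SCCS
Why: Lewis-acid-mediated transthioacetalisation at the acylal carbon C20 should open only the alkoxy γ-lactone, releasing the C9 carboxylic acid and the menthol auxiliary, while the bridged lactone has no acetal carbon and stays closed.

Step 5
Reactants: 6 dithiolane acid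
Product: 7 bridged lactone acid (C2(=O)–O12 bridge on the α face; C9 CO2H on C10 and C20 methyl on C11, both β; C13=C14)
Conditions: Bu3SnH (excess), AIBN (cat.), PhMe, 110 °C
Reagents that add atoms: none
Why: Radical chain reduction with Bu3SnH, in which the stannyl radical should cleave both C–S bonds of the dithiolane (C20 becomes the C11 methyl group) and the alkenyl C13–Br bond, with no stereocentre involved in any radical step.

Step 6
Reactants: 7 bridged lactone acid
Product: 9 bridged lactone alcohol (C9 hydroxymethyl), via mixed carbonic anhydride 8 (not isolated)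
Conditions: ClCO2Et, Et3N, THF, −10 °C; then NaBH4, H2O, 0 °C
Reagents that add atoms: none
Why: Reduction of a carboxylic acid through its mixed carbonic anhydride, where NaBH4 should reduce the activated acyl group much faster than the bridged lactone, and the freed C9 alcohol should not translactonise because a trans-fused γ-lactone would force the C1 and C11 methyl groups syn-diaxial.

Step 7
Reactants: 9 bridged lactone alcohol
Product: 10 bridged lactone C9 TES ether
Conditions: Et3SiCl, imidazole, CH2Cl2, 0 °C
Reagents that add atoms: chlorotriethylsilane, CC[Si](Cl)(CC)CC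
Why: Silylation of a primary alcohol with a silyl chloride, giving an ether that survives the organolithium steps and can later be oxidised directly to the C9 aldehyde.

Step 8
Reactants: 10 bridged lactone C9 TES ether
Product: 11 ring A hydroxy ketone (acetyl group on C1 = C2 ketone with C3 methyl; free 12-hydroxyl; C9 CH2OTES)
Conditions: MeLi (1.05 equiv), THF, −78 °C; then H2O
Reagents that add atoms: methyllithium, [Li]C
Why: Addition of an organolithium to a lactone, where the bicyclic lithium hemiketal should persist at −78 °C and collapse on work-up to the C2 methyl ketone and the 12-hydroxyl, so that C3 is added and the bridge that fixed C2 and O12 cis is released.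

Step 9
Reactants: 11 ring A hydroxy ketone
Product: 12 C12 tert-butyldimethylsilyl (TBS) ether of 11
Conditions: tBuMe2SiCl, imidazole, DMF, 40 °C
Reagents that add atoms: tert-butylchlorodimethylsilane, CC(C)(C)[Si](C)(C)Cl
Why: Silylation of the secondary allylic alcohol with a silyl chloride (a silyl triflate could enolise the methyl ketone) should trap the open hydroxy ketone, and the TBS ether is chosen to outlast every TES ether.

Step 10
Reactants: 13 prop-2-yn-1-ol
Product: 15 (Z)-3-iodo-2-methylprop-2-en-1-ol, via alkenylmagnesium alkoxide 14 (not isolated)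
Conditions: MeMgBr (2.5 equiv), CuI (10 mol %), THF, −10 °C → rt; then I2, −78 → 0 °C
Reagents that add atoms: methylmagnesium bromide, C[Mg]Br; iodine, II
Why: Copper-catalysed carbomagnesiation of a propargylic alkoxide, in which methyl should add to C2 and magnesium to C3 cis to the CH2O group (chelated magnesacycle), so that iodinolysis with retention gives the Z iodide with iodine and the CH2 group (the later C6 substituent and C4) cis.

Step 11
Reactants: 15 (Z)-3-iodo-2-methylprop-2-en-1-ol
Product: 16 (Z)-3-bromo-1-iodo-2-methylprop-1-ene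
Conditions: CBr4, PPh3, CH2Cl2, 0 °C
Reagents that add atoms: tetrabromomethane, BrC(Br)(Br)Br
Why: Appel bromination of a primary allylic alcohol, which should proceed by SN2 displacement without touching the alkene geometry or the alkenyl iodide.

Step 12
Reactants: 12 C12 TBS ether methyl ketone; 16 (Z)-3-bromo-1-iodo-2-methylprop-1-ene
Product: 18 C2 ketone carrying the complete C3–C6 (Z)-iodoalkene arm, via lithium enolate 17 (not isolated)
Conditions: LiN(iPr)2, THF, −78 °C; then 16, −78 → −20 °C
Reagents that add atoms: none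
Why: Kinetic enolate alkylation, in which the ketone can only enolise toward C3 because C1 is quaternary and SN2 attack on the allylic bromide should join C3 to C4 while the alkenyl iodide stays inert, completing the C2–C6 arm with its Z alkene.

Step 13
Reactants: 18 C2 ketone
Product: 19 (2R)-alcohol
Conditions: (S)-2-methyl-CBS-oxazaborolidine (0.5 equiv), catecholborane, PhMe, −78 → −40 °C
Reagents that add atoms: none
Why: Corey–Bakshi–Shibata reduction, in which the (S)-oxazaborolidine should deliver hydride to the ketone face that gives the 2R alcohol (quaternary C1 as the large group, the C3 methylene as the small one; reagent control), while catecholborane leaves the alkenes alone.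

Step 14
Reactants: 19 (2R)-alcohol
Product: 20 C2 TES ether
Conditions: Et3SiOTf, 2,6-lutidine, CH2Cl2, −78 °C
Reagents that add atoms: triethylsilyl trifluoromethanesulfonate, CC[Si](CC)(CC)OS(=O)(=O)C(F)(F)F
Why: Silylation of a hindered secondary alcohol with a silyl triflate and a hindered base, a reaction that does not touch the existing silyl ethers or the C2 stereocentre.

Step 15
Reactants: 20 C2 TES ether
Product: 21 ring A C9 aldehyde
Conditions: (COCl)2, DMSO, CH2Cl2, −78 → −30 °C; then Et3N, −78 → 0 °C
Reagents that add atoms: none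
Why: Swern oxidation applied directly to a primary TES ether, in which the chlorosulfonium salt should cleave and oxidise only the unhindered primary silyl ether at C9 while the secondary TES and TBS ethers survive, and the cold amine stage limits epimerisation at C10.

Step 16
Reactants: 22 dimethyl (S)-malate
Product: 24 dimethyl (2S,3R)-2-hydroxy-3-methylbutanedioate, via dilithium alkoxide enolate 23 (not isolated)
Conditions: LiN(SiMe3)2 (2.2 equiv), THF, −78 → −20 °C; then MeI, −78 → 0 °C; then AcOH
Reagents that add atoms: iodomethane, CI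
Why: Fráter–Seebach alkylation, in which the chelated dianion should be methylated on the enolate face away from the ester group on the carbinol carbon to give the anti (2S,3R) diester, which sets C17 with its methyl group C18.

Step 17
Reactants: 24 dimethyl (2S,3R)-2-hydroxy-3-methylbutanedioate
Product: 25 (2S,3R)-2-hydroxy-3-methylbutanedioic acid
Conditions: LiOH, THF–H2O, 0 °C → rt; then aq. HCl
Reagents that add atoms: lithium hydroxide, [Li+].[OH-]
Why: Ester saponification under mild conditions, which should leave both stereocentres untouched.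

Step 18
Reactants: 25 (2S,3R)-2-hydroxy-3-methylbutanedioic acid
Product: 26 (2R)-2-[(2S,4S)-2-tert-butyl-5-oxo-1,3-dioxolan-4-yl]propanoic acid
Conditions: tBuCHO, TsOH (cat.), H2SO4 (cat.), pentane, reflux (water separator)
Reagents that add atoms: pivalaldehyde, CC(C)(C)C=O
Why: Acetalisation of the α-hydroxy acid unit, which should give the five-membered dioxolanone in preference to the six-membered dioxanone and, under equilibrating acid, the cis isomer that stores the C8 configuration in the acetal centre.

Step 19
Reactants: 26 dioxolanone acid; 21 ring A C9 aldehyde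
Product: 29 C9 TES ether of the aldol adduct (dioxolanone holding C7 and O8; C19 acid), via dilithium enolate 27 (not isolated), via dilithium aldolate 28 (not isolated)
Conditions: LiN(SiMe3)2 (2.1 equiv), THF, −78 °C; then 21, −78 °C; then Et3SiOTf (1.2 equiv), −78 → −40 °C; then AcOH
Reagents that add atoms: triethylsilyl trifluoromethanesulfonate, CC[Si](CC)(CC)OS(=O)(=O)C(F)(F)F
Why: Aldol addition of a dioxolanone enolate (self-regeneration of a stereocentre), in which the aldehyde should add anti to the tert-butyl group (C8 with retention), the Zimmerman–Traxler chair of the ring-fixed enolate places O8 and O9 anti, and this pairing coincides with Felkin–Anh attack on the aldehyde (C1 as the large group at C10), so that C9 is expected as 9R, while silylation of the aldolate before protonation blocks retro-aldol and lactonisation onto C19.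

Step 20
Reactants: 29 C9 TES ether dioxolanone acid
Product: 32 tris-TES ether acid (C7/C8/C9 OTES; C19 CO2H), via lithium carboxylate diol 30 (not isolated), via silyl ester 31 (not isolated)
Conditions: LiN(SiMe3)2 (1.0 equiv), THF, −78 °C; then LiBH4, 0 °C → rt; MeOH, evaporation of volatiles; then Et3SiOTf (excess), 2,6-lutidine, CH2Cl2, 0 °C → rt; aq. NaHCO3, then pH 5 buffer
Reagents that add atoms: triethylsilyl trifluoromethanesulfonate, CC[Si](CC)(CC)OS(=O)(=O)C(F)(F)F
Why: Hydride reduction of the acylal-type lactone carbonyl (C7) to the primary alcohol with loss of the acetal carbon, done on the lithium carboxylate so that C19 is neither reduced nor able to lactonise, followed by silylation of the primary C7 and tertiary C8 hydroxyls before any acidic contact and hydrolysis of the silyl ester on work-up.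

Step 21
Reactants: 32 tris-TES ether acid
Product: 33 C19 methyl ester
Conditions: MeI, KHCO3, DMF, rt
Reagents that add atoms: iodomethane, CI
Why: O-Alkylation of a carboxylate (SN2 on iodomethane) under weakly basic conditions, which should form the methyl ester without epimerising C17 or disturbing the silyl ethers.

Step 22
Reactants: 33 C19 methyl ester
Product: 34 seco C6 iodoalkene C7 aldehyde with C19 methyl ester
Conditions: (COCl)2, DMSO, CH2Cl2, −78 → −30 °C; then Et3N, −78 → 0 °C
Reagents that add atoms: none
Why: Swern oxidation of the primary TES ether, which should give the C7 aldehyde without passing through the free C7 alcohol (it would lactonise onto C19) and without cleaving the secondary and tertiary silyl ethers, and C8 cannot epimerise because it is quaternary.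

Step 23
Reactants: 34 seco C6 iodoalkene C7 aldehyde with C19 methyl ester
Product: 36 silyl-protected bicyclic lactone core, via chromium alkoxide 35 (not isolated)
Conditions: CrCl2 (10 equiv), NiCl2 (2 mol %), degassed DMSO–THF, 25 °C, slow addition of 34 (final 0.002 M); then aq. NH4Cl
Reagents that add atoms: none
Why: Divalent chromium reduces NiCl2 to zerovalent nickel, which inserts into the C6–I bond; transmetalation gives a Z-alkenyl species of trivalent chromium that adds to the C7 aldehyde with retention of the alkene geometry. The closest known reaction type is the Nozaki–Hiyama–Kishi macrocyclisation of alkenyl iodides onto aldehydes. The ten-membered ring closes by this carbonyl addition (C6–C7 bond, exo-trig at the aldehyde carbon), and the γ-lactone closes when the C7 alkoxide 35 attacks the C19 methyl ester (5-exo-trig acyl substitution, methoxide leaving), in the flask or on the mildly acidic work-up. The new stereocentre C7 is set by the aldehyde face that is attacked: in the polar Felkin–Anh arrangement the alkenyl group enters anti to the C8–O bond and past the smaller C17 branch instead of the C9 arm, which corresponds to the 7S lactone with C6 and C9 trans on the five-membered ring. The step needs chemoselectivity for the aldehyde over the ester and silyl ethers, retention of the Z alkene and ring closure over oligomerisation; the low basicity of the organochromium reagent, the preformed Z iodide from step 10 and high dilution should secure these.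

Step 24
Reactants: 36 silyl-protected bicyclic lactone core
Product: 37 2,9-diol (C8 OTES and C12 OTBS kept)
Conditions: HF·pyridine, pyridine, THF, 0 °C
Reagents that add atoms: none
Why: Buffered fluoride desilylation, which should remove the two secondary TES ethers much faster than the tertiary TES ether at C8 and the TBS ether at C12.

Step 25
Reactants: 37 2,9-diol
Product: 38 2,9-diacetate
Conditions: Ac2O, DMAP (cat.), pyridine, CH2Cl2, rt
Reagents that add atoms: acetic anhydride, CC(=O)OC(C)=O
Why: Nucleophile-catalysed acylation of the two free secondary alcohols, the only hydroxyls exposed at this stage.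

Step 26
Reactants: 38 2,9-diacetate
Product: 39 8,12-diol 2,9-diacetate
Conditions: HF·pyridine (excess), THF, rt
Reagents that add atoms: none
Why: Fluoride desilylation under mildly acidic conditions, which should cleave the TBS ether and the tertiary TES ether without acyl migration or lactone opening.

Step 27
Reactants: 39 8,12-diol 2,9-diacetate
Product: 40 target CNP0211702.1
Conditions: (PrCO)2O, DMAP (cat.), pyridine, CH2Cl2, 0 °C
Reagents that add atoms: butanoic anhydride, CCCC(=O)OC(=O)CCC
Why: Selective acylation of the secondary allylic 12-hydroxyl, since the tertiary 8-hydroxyl flanked by C7, C9 and C17 should not be acylated under these mild conditions.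

Compound list
1 | 5-hydroxyfuran-2(5H)-one (racemic, configurationally labile) | O=C1C=CC(O)O1 | starting material
2 | (5S)-5-[(1S,2R,5S)-menthyloxy]furan-2(5H)-one | O=C1C=C[C@@H](O[C@H]2C[C@@H](C)CC[C@@H]2C(C)C)O1 | intermediate
3 | 3,5-dibromo-2H-pyran-2-one | O=C1OC=C(Br)C=C1Br | starting material
4 | 5-bromo-3-methyl-2H-pyran-2-one | CC1=CC(Br)=COC1=O | intermediate
5 | endo/anti cycloadduct: ring A (C13 bromide) bridged on the α face by the C2(=O)–O12 lactone and cis-fused on the β face across C10–C11 to the γ-lactone C9(=O)–O–C20H(O-menthyl), menthyloxy group on the outer face | O=C1O[C@@H]2C(Br)=C[C@@]1(C)[C@@H]3[C@H]2[C@@H](O[C@H]4C[C@@H](C)CC[C@@H]4C(C)C)OC3=O | intermediate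
6 | bridged lactone (C13 bromide) with C9 carboxylic acid on C10 and 1,3-dithiolan-2-yl (C20) on C11, both β | O=C1O[C@@H]2C(Br)=C[C@@]1(C)[C@H]([C@H]2C3SCCS3)C(=O)O | intermediate
7 | bridged lactone acid: C2(=O)–O12 bridge (α), C9 CO2H on C10 (β), C20 methyl on C11 (β), C13=C14 | O=C1O[C@@H]2C=C[C@@]1(C)[C@H]([C@H]2C)C(=O)O | intermediate
8 | mixed ethyl carbonic anhydride of 7 | O=C1O[C@@H]2C=C[C@@]1(C)[C@H]([C@H]2C)C(=O)OC(=O)OCC | intermediate
9 | bridged lactone alcohol (C9 hydroxymethyl) | O=C1O[C@@H]2C=C[C@@]1(C)[C@H]([C@H]2C)CO | intermediate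
10 | bridged lactone C9 TES ether | O=C1O[C@@H]2C=C[C@@]1(C)[C@H]([C@H]2C)CO[Si](CC)(CC)CC | intermediate
11 | ring A hydroxy ketone: C1 methyl and acetyl (C2 ketone, C3 methyl), C10 CH2OTES, C11 methyl, 12-hydroxyl, C13=C14; C1, C10, C11, C12 as in the target | O[C@@H]1C=C[C@@](C(C)=O)(C)[C@H]([C@H]1C)CO[Si](CC)(CC)CC | intermediate
12 | C12 TBS ether of 11 | CC(C)(C)[Si](C)(C)O[C@@H]1C=C[C@@](C(C)=O)(C)[C@H]([C@H]1C)CO[Si](CC)(CC)CC | intermediate
13 | prop-2-yn-1-ol | C#CCO | starting material
14 | bromomagnesium (Z)-3-(bromomagnesio)-2-methylprop-2-en-1-olate | Br[Mg]/C=C(/C)CO[Mg]Br | intermediate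
15 | (Z)-3-iodo-2-methylprop-2-en-1-ol | OC/C(C)=C\I | intermediate
16 | (Z)-3-bromo-1-iodo-2-methylprop-1-ene | BrC/C(C)=C\I | intermediate
17 | lithium enolate of 12 (C2 enolate toward C3) | [Li+].CC(C)(C)[Si](C)(C)O[C@@H]1C=C[C@@](C([O-])=C)(C)[C@H]([C@H]1C)CO[Si](CC)(CC)CC | intermediate
18 | C2 ketone with C3–C4–C5(Me)=C6(Z)–I arm; C9 CH2OTES; C12 OTBS | CC(C)(C)[Si](C)(C)O[C@@H]1C=C[C@@](C(=O)CC/C(C)=C\I)(C)[C@H]([C@H]1C)CO[Si](CC)(CC)CC | intermediate
19 | (2R)-alcohol of 18 | CC(C)(C)[Si](C)(C)O[C@@H]1C=C[C@@]([C@H](O)CC/C(C)=C\I)(C)[C@H]([C@H]1C)CO[Si](CC)(CC)CC | intermediate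
20 | C2 TES ether of 19 | CC(C)(C)[Si](C)(C)O[C@@H]1C=C[C@@]([C@H](O[Si](CC)(CC)CC)CC/C(C)=C\I)(C)[C@H]([C@H]1C)CO[Si](CC)(CC)CC | intermediate
21 | ring A C9 aldehyde (C2 OTES, C12 OTBS, Z-iodoalkene arm) | CC(C)(C)[Si](C)(C)O[C@@H]1C=C[C@@]([C@H](O[Si](CC)(CC)CC)CC/C(C)=C\I)(C)[C@H]([C@H]1C)C=O | intermediate
22 | dimethyl (S)-malate | COC(=O)C[C@H](O)C(=O)OC | starting material
23 | dilithium alkoxide enolate of 22 | [Li+].[Li+].CO/C([O-])=C/[C@H]([O-])C(=O)OC | intermediate
24 | dimethyl (2S,3R)-2-hydroxy-3-methylbutanedioate | COC(=O)[C@H](C)[C@H](O)C(=O)OC | intermediate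
25 | (2S,3R)-2-hydroxy-3-methylbutanedioic acid | OC(=O)[C@H](C)[C@H](O)C(=O)O | intermediate
26 | (2R)-2-[(2S,4S)-2-tert-butyl-5-oxo-1,3-dioxolan-4-yl]propanoic acid (cis-dioxolanone) | OC(=O)[C@H](C)[C@@H]1O[C@H](C(C)(C)C)OC1=O | intermediate
27 | dilithium enolate carboxylate of 26 | [Li+].[Li+].[O-]C(=O)[C@H](C)C1=C([O-])O[C@@H](C(C)(C)C)O1 | intermediate
28 | dilithium aldolate (C9 alkoxide, C19 carboxylate) | [Li+].[Li+].CC(C)(C)[Si](C)(C)O[C@@H]1C=C[C@@]([C@H](O[Si](CC)(CC)CC)CC/C(C)=C\I)(C)[C@H]([C@H]1C)[C@@H]([O-])[C@@]2([C@@H](C)C([O-])=O)O[C@H](C(C)(C)C)OC2=O | intermediate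
29 | aldol adduct as C9 TES ether: C8 in the dioxolanone (C7 carbonyl, O8, tert-butyl acetal), C17 methyl, C19 acid | CC(C)(C)[Si](C)(C)O[C@@H]1C=C[C@@]([C@H](O[Si](CC)(CC)CC)CC/C(C)=C\I)(C)[C@H]([C@H]1C)[C@@H](O[Si](CC)(CC)CC)[C@@]2([C@@H](C)C(=O)O)O[C@H](C(C)(C)C)OC2=O | intermediate
30 | lithium carboxylate 7,8-diol (C9 OTES) | [Li+].CC(C)(C)[Si](C)(C)O[C@@H]1C=C[C@@]([C@H](O[Si](CC)(CC)CC)CC/C(C)=C\I)(C)[C@H]([C@H]1C)[C@@H](O[Si](CC)(CC)CC)[C@@]([C@@H](C)C([O-])=O)(O)CO | intermediate
31 | TES ester of 32 | CC(C)(C)[Si](C)(C)O[C@@H]1C=C[C@@]([C@H](O[Si](CC)(CC)CC)CC/C(C)=C\I)(C)[C@H]([C@H]1C)[C@@H](O[Si](CC)(CC)CC)[C@@]([C@@H](C)C(=O)O[Si](CC)(CC)CC)(O[Si](CC)(CC)CC)CO[Si](CC)(CC)CC | intermediate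
32 | C19 acid with C7 (primary), C8 (tertiary) and C9 TES ethers | CC(C)(C)[Si](C)(C)O[C@@H]1C=C[C@@]([C@H](O[Si](CC)(CC)CC)CC/C(C)=C\I)(C)[C@H]([C@H]1C)[C@@H](O[Si](CC)(CC)CC)[C@@]([C@@H](C)C(=O)O)(O[Si](CC)(CC)CC)CO[Si](CC)(CC)CC | intermediate
33 | C19 methyl ester of 32 | CC(C)(C)[Si](C)(C)O[C@@H]1C=C[C@@]([C@H](O[Si](CC)(CC)CC)CC/C(C)=C\I)(C)[C@H]([C@H]1C)[C@@H](O[Si](CC)(CC)CC)[C@@]([C@@H](C)C(=O)OC)(O[Si](CC)(CC)CC)CO[Si](CC)(CC)CC | intermediate
34 | seco C6 iodoalkene C7 aldehyde with C19 methyl ester (C2, C8, C9 OTES; C12 OTBS) | CC(C)(C)[Si](C)(C)O[C@@H]1C=C[C@@]([C@H](O[Si](CC)(CC)CC)CC/C(C)=C\I)(C)[C@H]([C@H]1C)[C@@H](O[Si](CC)(CC)CC)[C@@]([C@@H](C)C(=O)OC)(O[Si](CC)(CC)CC)C=O | intermediate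
35 | dichlorochromium alkoxide (trivalent chromium) of the ten-membered C7 carbinol with the C19 methyl ester still open | CC(C)(C)[Si](C)(C)O[C@@H]1C=C[C@@]2(C)[C@H]([C@H]1C)[C@@H](O[Si](CC)(CC)CC)[C@@]([C@@H](C)C(=O)OC)(O[Si](CC)(CC)CC)[C@H](/C=C(/C)CC[C@H]2O[Si](CC)(CC)CC)O[Cr](Cl)Cl | intermediate
36 | silyl-protected bicyclic lactone core (C2, C8, C9 OTES; C12 OTBS; 5Z; 7S) | CC(C)(C)[Si](C)(C)O[C@@H]1C=C[C@@]2(C)[C@H]([C@H]1C)[C@@H](O[Si](CC)(CC)CC)[C@@]1(O[Si](CC)(CC)CC)[C@H](/C=C(/C)CC[C@H]2O[Si](CC)(CC)CC)OC(=O)[C@@H]1C | intermediate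
37 | 2,9-diol (C8 OTES, C12 OTBS) | CC(C)(C)[Si](C)(C)O[C@@H]1C=C[C@@]2(C)[C@H]([C@H]1C)[C@@H](O)[C@@]1(O[Si](CC)(CC)CC)[C@H](/C=C(/C)CC[C@H]2O)OC(=O)[C@@H]1C | intermediate
38 | 2,9-diacetate (C8 OTES, C12 OTBS) | CC(C)(C)[Si](C)(C)O[C@@H]1C=C[C@@]2(C)[C@H]([C@H]1C)[C@@H](OC(C)=O)[C@@]1(O[Si](CC)(CC)CC)[C@H](/C=C(/C)CC[C@H]2OC(C)=O)OC(=O)[C@@H]1C | intermediate
39 | 8,12-diol 2,9-diacetate | O[C@@H]1C=C[C@@]2(C)[C@H]([C@H]1C)[C@@H](OC(C)=O)[C@@]1(O)[C@H](/C=C(/C)CC[C@H]2OC(C)=O)OC(=O)[C@@H]1C | intermediate
40 | CNP0211702.1 (2,9-diacetate 12-butanoate 8-ol) | CCCC(=O)O[C@@H]1C=C[C@@]2(C)[C@H]([C@H]1C)[C@@H](OC(C)=O)[C@@]1(O)[C@H](/C=C(/C)CC[C@H]2OC(C)=O)OC(=O)[C@@H]1C | target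

Total step count: 27.
Longest linear sequence: 21 steps (3 → 4 → 5 → 6 → 7 → 9 → 10 → 11 → 12 → 18 → 19 → 20 → 21 → 29 → 32 → 33 → 34 → 36 → 37 → 38 → 39 → 40; steps 2–9, 12–15 and 19–27).

Steps most likely to fail

Step 23 (ring closure). The alkenylchromium addition may prefer the other face of the C7 aldehyde, or the strained ten-membered transition state may be slow enough for intermolecular addition to compete. The fallback moves the control of C7 from the C–C bond formation to a ketone reduction; it sets out from 34 and comes back at 36. The same closure would be run and the C7-epimeric lactone F1 collected. Its lactone would be opened with MeNH(OMe)·HCl and Me3Al to the hydroxy Weinreb amide F2. The allylic C7 alcohol would be oxidised with Dess–Martin periodinane to the enone amide F3. Reduction from the opposite face (NaBH4 with CeCl3 at −78 °C, or a borane reduction under oxazaborolidine control if the substrate bias is too small) would give the 7S hydroxy amide F4, which should close to 36 with loss of the amine on treatment with pyridinium p-toluenesulfonate.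

Step 3 (cycloaddition). The hindered alkoxybutenolide may add too slowly, the adduct may lose CO2, or the regio- and facial selectivity may erode. The fallback gives up auxiliary control in favour of a less hindered dienophile and a classical resolution; it sets out from 4 and comes back at 7. Pyrone 4 and commercial furan-2(5H)-one would be combined under the same pressure to give the racemic endo lactone adduct F5. Sodium benzeneselenolate (from PhSeSePh and NaBH4, DMF, 120 °C) would open the γ-lactone by SN2 attack at its CH2–O carbon to give the seleno acid F6. Bu3SnH with AIBN would remove selenium and bromine to give the racemic acid F7. Crystallisation of the 1-phenylethylammonium salt F8 (using the amine enantiomer whose salt with 7 is the less soluble) and acidification would return 7.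

Step 19 (aldol). The basic dianion may enolise the α-branched aldehyde with epimerisation at C10, the congested C8–C9 bond may form slowly, or the aldolate may revert before it is silylated. The fallback replaces the basic lithium enolate by a neutral nucleophile under Lewis acid activation; it sets out from 26 and 21 and comes back at 29. Acid 26 would be converted with LiN(SiMe3)2 and Et3SiCl into the bis-silyl ketene acetal F9. A Mukaiyama aldol addition of F9 to 21 with catalytic Et3SiOTf at −78 °C (open transition state, attack anti to the tert-butyl group and Felkin–Anh at the aldehyde, silyl transfer to O9) would give the silyl ester F10, whose hydrolysis on work-up gives 29.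

Further compounds
F1 | step 23 | C7 epimer of lactone 36 | CC(C)(C)[Si](C)(C)O[C@@H]1C=C[C@@]2(C)[C@H]([C@H]1C)[C@@H](O[Si](CC)(CC)CC)[C@@]1(O[Si](CC)(CC)CC)[C@@H](/C=C(/C)CC[C@H]2O[Si](CC)(CC)CC)OC(=O)[C@@H]1C
F2 | step 23 | 7-epi C7 hydroxy C19 N-methoxy-N-methylamide | CC(C)(C)[Si](C)(C)O[C@@H]1C=C[C@@]2(C)[C@H]([C@H]1C)[C@@H](O[Si](CC)(CC)CC)[C@@]([C@@H](C)C(=O)N(C)OC)(O[Si](CC)(CC)CC)[C@@H](/C=C(/C)CC[C@H]2O[Si](CC)(CC)CC)O
F3 | step 23 | C7 ketone (enone) C19 N-methoxy-N-methylamide | CC(C)(C)[Si](C)(C)O[C@@H]1C=C[C@@]2(C)[C@H]([C@H]1C)[C@@H](O[Si](CC)(CC)CC)[C@@]([C@@H](C)C(=O)N(C)OC)(O[Si](CC)(CC)CC)C(=O)/C=C(/C)CC[C@H]2O[Si](CC)(CC)CC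
F4 | step 23 | 7S C7 hydroxy C19 N-methoxy-N-methylamide | CC(C)(C)[Si](C)(C)O[C@@H]1C=C[C@@]2(C)[C@H]([C@H]1C)[C@@H](O[Si](CC)(CC)CC)[C@@]([C@@H](C)C(=O)N(C)OC)(O[Si](CC)(CC)CC)[C@H](/C=C(/C)CC[C@H]2O[Si](CC)(CC)CC)O
F5 | step 3 | racemic endo adduct of 4 with furan-2(5H)-one (relative configuration shown) | O=C1O[C@@H]2C(Br)=C[C@@]1(C)[C@@H]3[C@H]2COC3=O
F6 | step 3 | racemic seleno acid (C20 CH2SePh on C11, C9 CO2H on C10, C13 bromide; relative configuration shown) | O=C1O[C@@H]2C(Br)=C[C@@]1(C)[C@H]([C@H]2C[Se]c3ccccc3)C(=O)O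
F7 | step 3 | racemic form of acid 7 (relative configuration shown) | O=C1O[C@@H]2C=C[C@@]1(C)[C@H]([C@H]2C)C(=O)O
F8 | step 3 | 1-phenylethylammonium salt of 7 (one amine enantiomer, its configuration not encoded in the SMILES) | CC([NH3+])c1ccccc1.O=C1O[C@@H]2C=C[C@@]1(C)[C@H]([C@H]2C)C([O-])=O
F9 | step 19 | bis(triethylsilyl) ketene acetal ester of 26 | CC[Si](CC)(CC)OC(=O)[C@H](C)C1=C(O[Si](CC)(CC)CC)O[C@@H](C(C)(C)C)O1
F10 | step 19 | triethylsilyl ester of 29 | CC(C)(C)[Si](C)(C)O[C@@H]1C=C[C@@]([C@H](O[Si](CC)(CC)CC)CC/C(C)=C\I)(C)[C@H]([C@H]1C)[C@@H](O[Si](CC)(CC)CC)[C@@]2([C@@H](C)C(=O)O[Si](CC)(CC)CC)O[C@H](C(C)(C)C)OC2=O
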